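A bench chemist charges L and Z in two flasks, north-west and east, and wants E.

- north-west: L 0.098 M; Z 0.0980 M; temperature 25 °C; time 80 min
- east: L 0.098 M; Z 0.0980 M; temperature 35 °C; time 80 min

    Q ⇌ X (K1 = 3.1, k1 = 0.051 min⁻¹, Ea1 = 89.0 kJ mol⁻¹, ΔH1 = −52.0 kJ mol⁻¹)
    Z ⇌ D (K2 = 0.96, k2 = 0.023 min⁻¹, Ea2 = 83.0 kJ mol⁻¹, ΔH2 = −75.0 kJ mol⁻¹)
    L + Z → Q + G (k3 = 0.67 L mol⁻¹ min⁻¹, Ea3 = 62.0 kJ mol⁻¹)
    Q ⇌ E (K4 = 3.1, k4 = 0.15 min⁻¹, Ea4 = 85.0 kJ mol⁻¹, ΔH4 = −31.0 kJ mol⁻¹)
    E + G → E.G (k5 = 1.4 L mol⁻¹ min⁻¹, Ea5 = 44.0 kJ mol⁻¹)
    (constants at 25 °C)

1. which of the two there is more of at the end, north-west (E / E.G)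
2. which of the two there is more of at the end, east (E / E.G)
3. amount of E at the end, in percent of the L charged, north-west
4. amount of E at the end, in percent of the L charged, east

- constants are those at 25 °C; use the activation energies and enthalpies for any other temperature

Each Q formed brings one G, and each capture removes one E and one G, so c(G) equals the pool Q + X + E. The bench rule is a pre-equilibrium: Q and E interconvert, so c(E)/c(Q) stands at the equilibrium constant of that step, 3.1 in north-west.

This rule has a border. E leaves by two ways: back to Q at 0.0484 min⁻¹, and into E.G at a rate constant that grows with c(G). In north-west the two are equal at c(G) = 0.0346 M. Call this c*, the concentration of G at which E returns to Q as fast as G catches it. Holding E steady gives c(E)/c(Q) = constant / (one + c(G)/c*). Well below c* the bench rule stands. At c* the ratio is half of the constant.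

In north-west c* is a third of the charged L. In east the return step climbs a barrier of 116 kJ mol⁻¹ against 44.0 kJ mol⁻¹ for capture, so c* rises to 0.0887 M, while the constant falls to 2.07. With c(G) at the north-west c*, the ratio is 1.55 in north-west and 1.49 in east. This reckoning stops there: it splits Q from E, but gives no pool size and so no amount of E.

The forecast puts E.G ahead in north-west and E.G ahead in east, with E at 7.8% and 7.2%. Its ground is this: “G and the pool Q+X+E are always equal, since each Q formed brings one G.” It goes on to amounts, which the reckoning above does not reach.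

The flasks give E.G at 45.2% against E at 8.22% in north-west, and E.G at 71.3% against E at 7.12% in east. Neither flask is at rest at 80 min. At 80.0 min north-west still holds L at 25.9%. After 800 min north-west holds L at 3.78%, E.G at 91.8% and E at 1.74%. At that time c(G) in north-west is 0.00437 M, less than c*, and the border rule gives c(E)/c(Q) = 2.75 against a reading of 2.81. After 800 min east holds L at 1.14% and E at 0.826%, with c(G) at 0.00184 M. Its rule gives 2.03 against a reading of 2.04.

(All constants belong to no real substance; the run is a simulation.)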